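The reading at 12.0 min is where I start: there the red run gives its highest reading of target, 39.9%, and the grey run its highest, 49.9%.

| flask | substrate | coupling partner | catalyst | remark | time |
|---|---|---|---|---|---|
| red | 0.40 M | 0.84 equiv | 0.086 mol% | run made earlier |  |
| grey | 0.40 M | 1.3 equiv | 0.086 mol% | run made earlier |  |
| flask | 0.40 M | 0.600 equiv | 0.086 mol% |  | 1.0 h |

| run | time / min | target / % |
|---|---|---|
| red | 4.00 | 26.1 |
| red | 12.0 | 39.9 |
| red | 30.0 | 38.4 |
| red | 80.0 | 26.0 |
| grey | 4.00 | 37.3 |
| grey | 12.0 | 49.9 |
| grey | 30.0 | 48.1 |
| grey | 80.0 | 32.1 |

(scatter of a reading: 0.5 percentage points)

- time, not beyond 1.0 h, at which the flask holds most target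
- the amount of target, in percent of the substrate charged, at that time
- the first time at which target reaches 15%, in the same percent, in min

In the red run the coupling partner is the limiting reagent, and that reading over its charge gives 0.475, the peak share: the highest target read, as a part of what the limiting reagent allows if one partner makes one target. That is about half, so I take the even split as the zero of my scale. The grey run, with substrate as the limiting reagent, also reads about half. With 0.600 equiv of coupling partner in this flask, the red share gives 28.5%.

My doubt is the reading itself. The scatter of 0.5 percentage points moves that estimate by 0.36 points. But the red run still reads 38.4% at 30.0 min, so its top may lie between the two readings and above the one I used. I therefore move up to the even split, and my own estimate is 30.0%.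

The forecast gives 33.5% at 0.34 h and the asked level at 2.5 min, on the ground that “Growth then stalls well before the partner runs out”. Its amount stands higher than mine.

The flask holds most target at 0.296 h, 31.0%, and reaches the asked level at 2.47 min. The forecast's amount and first time lie within their margins, but its time is later.

    substrate + coupling partner ⇌ target (K = 14.0 /M, k = 22.0 /M/h)
    substrate + coupling partner ⇌ isomer of the product A (K = 710 /M, k = 7.90 /M/h)
    target + catalyst ⇌ isomer of the product A + catalyst, rate k3*[catalyst]*[target] forward; the back reaction follows from the equilibrium constant (k = 100 /M/h)
    target ⇌ isomer of the product B (K = 2.50, k = 0.160 /h)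

At the best time the flask also holds 15.9% of isomer of the product A. The peak share of this flask is 0.517, against 0.475 read in the red run. For the neighbour charged with 0.360 equiv of coupling partner, 0.475 gives 17.1%, and that neighbour reaches 19.7%, a peak share of 0.547.

(The data are simulated with made-up constants; scatter was added.)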